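**Plan**
1. Retrosynthesis: the two MOM ethers are put back, then the bond between the ring A C2′ oxygen and Cγ is re-formed (reverse of a reductive benzylic ether cleavage) to give a flavan; the flavan is cut at Cα–Cβ and at O–Cγ into a ring A ortho-quinone methide and a ring B 6-vinylchroman.
2. Enabling feature: the ring A hydroxyl at C2′ is ortho to the chain carbon C1′, so O–C2′–C1′–Cα–Cβ–Cγ is the pyran ring of a flavan that carries ring B on Cγ (flavan C2).
3. Ring A, forward: 2,4-dihydroxybenzaldehyde, O-prenylation, Claisen shift to C5′ (1,1-dimethylallyl), MOM, reduction to the ortho-hydroxybenzyl alcohol (steps 1–6).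
4. Ring B, forward: 2-bromo-4,5-dimethoxybenzaldehyde; a propargyl ether Claisen cascade closes the dimethylpyran (first ring, step 9), then saturation, Wittig vinyl group, prenyl in place of bromine (steps 7–13).
5. Union: a [4+2] cycloaddition closes the flavan pyran (second ring, step 14), Li/NH3 reopens it at O–Cγ (step 15), acid frees the phenols (step 16).
6. Stereochemistry: kazinol D has no stereocentre; flavan C2 arises racemic and becomes a methylene in step 15.

Key step: step 14

Remark (assumption): compounds 1, 2, 9, 11 and 17 are taken as commercial; the racemic flavan 23 is written without a configuration descriptor.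

**Route**

Step 1
Reactants: 1 2,4-dihydroxybenzaldehyde; 2 prenyl bromide (1-bromo-3-methylbut-2-ene)
Product: 3 2-hydroxy-4-[(3-methylbut-2-en-1-yl)oxy]benzaldehyde
Conditions: 2 (1.05 equiv), K2CO3 (1.0 equiv), acetone, 50 °C
Reagents that add atoms: prenyl bromide (2), CC(C)=CCBr
Why: Williamson etherification; the 2-hydroxyl is hydrogen-bonded to the aldehyde and less acidic than the 4-hydroxyl, so one equivalent of base should alkylate O4 only.

Step 2
Reactants: 3 2-hydroxy-4-[(3-methylbut-2-en-1-yl)oxy]benzaldehyde
Product: 4 4-[(3-methylbut-2-en-1-yl)oxy]-2-[(triisopropylsilyl)oxy]benzaldehyde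
Conditions: TIPSCl, imidazole, DMF, rt
Reagents that add atoms: chlorotriisopropylsilane (TIPSCl), CC(C)[Si](Cl)(C(C)C)C(C)C
Why: Imidazole-promoted silylation of the phenol; the bulky silyl ether removes the chelate that would steer the coming rearrangement to C3, shields C3 and is slow to move between oxygens.

Step 3
Reactants: 4 4-[(3-methylbut-2-en-1-yl)oxy]-2-[(triisopropylsilyl)oxy]benzaldehyde
Product: 5 4-hydroxy-5-(2-methylbut-3-en-2-yl)-2-[(triisopropylsilyl)oxy]benzaldehyde
Conditions: PhNEt2, 190 °C, sealed tube
Reagents that add atoms: none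
Why: Aromatic Claisen rearrangement ([3,3] shift with allylic inversion, then enolization) should deliver the 1,1-dimethylallyl group to C5, because C3 lies between the silyloxy and allyloxy groups; aldehyde and silyl ether tolerate the neutral thermal conditions.

Step 4
Reactants: 5 4-hydroxy-5-(2-methylbut-3-en-2-yl)-2-[(triisopropylsilyl)oxy]benzaldehyde
Product: 6 4-(methoxymethoxy)-5-(2-methylbut-3-en-2-yl)-2-[(triisopropylsilyl)oxy]benzaldehyde
Conditions: MOMCl, i-Pr2NEt, CH2Cl2, 0 °C to rt
Reagents that add atoms: chloromethyl methyl ether (MOMCl), COCCl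
Why: O-alkylation of the phenol to a MOM acetal under amine base, leaving aldehyde and silyl ether untouched; the protected O4 later prevents para-quinone methide formation and abnormal Claisen chemistry in the hot key step.

Step 5
Reactants: 6 4-(methoxymethoxy)-5-(2-methylbut-3-en-2-yl)-2-[(triisopropylsilyl)oxy]benzaldehyde
Product: 7 2-hydroxy-4-(methoxymethoxy)-5-(2-methylbut-3-en-2-yl)benzaldehyde
Conditions: TBAF, AcOH, THF, 0 °C
Reagents that add atoms: none
Why: Fluoride-mediated cleavage of the aryl silyl ether, buffered with acetic acid so that the MOM acetal, the aldehyde and the alkene are not affected.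

Step 6
Reactants: 7 2-hydroxy-4-(methoxymethoxy)-5-(2-methylbut-3-en-2-yl)benzaldehyde
Product: 8 2-(hydroxymethyl)-5-(methoxymethoxy)-4-(2-methylbut-3-en-2-yl)phenol
Conditions: NaBH4, MeOH, 0 °C; pH 7 buffer
Reagents that add atoms: none
Why: Borohydride reduction of the aldehyde to the benzylic alcohol; the work-up is kept neutral because the MOM-oxy group para to the benzylic carbon makes the product prone to acid-induced quinone methide formation.

Step 7
Reactants: 9 2-bromo-4,5-dimethoxybenzaldehyde
Product: 10 2-bromo-4,5-dihydroxybenzaldehyde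
Conditions: BBr3, CH2Cl2, −78 °C to rt; H2O
Reagents that add atoms: none
Why: Lewis-acid ether cleavage (BBr3 demethylation) of both methyl ethers; aldehyde and aryl bromide are retained, and the bromine already marks the carbon that will carry the prenyl group.

Step 8
Reactants: 10 2-bromo-4,5-dihydroxybenzaldehyde; 11 3-chloro-3-methylbut-1-yne
Product: 12 2-bromo-5-hydroxy-4-[(2-methylbut-3-yn-2-yl)oxy]benzaldehyde
Conditions: 11, DBU (1.05 equiv), CuCl2 (1 mol %), MeCN, 0 °C
Reagents that add atoms: 3-chloro-3-methylbut-1-yne (11), C#CC(C)(C)Cl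
Why: Copper-catalysed O-alkylation of a phenol with a tertiary propargylic chloride; one equivalent of DBU ionizes only the more acidic 4-hydroxyl (para to the aldehyde), so the ether should form there.

Step 9
Reactants: 12 2-bromo-5-hydroxy-4-[(2-methylbut-3-yn-2-yl)oxy]benzaldehyde
Product: 14 5-bromo-8-hydroxy-2,2-dimethyl-2H-chromene-6-carbaldehyde, via allenylphenol 13 (not isolated)
Conditions: PhNEt2, 170 °C
Reagents that add atoms: none
Why: Aryl propargyl ether Claisen cascade, in which a [3,3] shift to C3 (the only free ortho carbon) and enolization give 13, whose 1,5-hydrogen shift and oxa-6π electrocyclization close the 2,2-dimethylpyran ring.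

Step 10
Reactants: 14 5-bromo-8-hydroxy-2,2-dimethyl-2H-chromene-6-carbaldehyde
Product: 15 5-bromo-8-(methoxymethoxy)-2,2-dimethyl-2H-chromene-6-carbaldehyde
Conditions: MOMCl, i-Pr2NEt, CH2Cl2, 0 °C to rt
Reagents that add atoms: chloromethyl methyl ether (MOMCl), COCCl
Why: MOM protection of the phenol by O-alkylation, giving the same protecting group as on ring A so that one acidic step frees both at the end.

Step 11
Reactants: 15 5-bromo-8-(methoxymethoxy)-2,2-dimethyl-2H-chromene-6-carbaldehyde
Product: 16 5-bromo-8-(methoxymethoxy)-2,2-dimethylchroman-6-carbaldehyde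
Conditions: H2 (3 atm), RhCl(PPh3)3 (5 mol %), PhMe/EtOH, 40 °C
Reagents that add atoms: none
Why: Homogeneous rhodium-catalysed hydrogenation saturates the cis-disubstituted chromene alkene while the aryl bromide, the aryl aldehyde and the MOM acetal stay intact, which palladium on carbon would not guarantee.

Step 12
Reactants: 16 5-bromo-8-(methoxymethoxy)-2,2-dimethylchroman-6-carbaldehyde; 17 methyltriphenylphosphonium bromide
Product: 18 5-bromo-8-(methoxymethoxy)-2,2-dimethyl-6-vinylchroman
Conditions: 17, KOtBu, THF, 0 °C to rt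
Reagents that add atoms: methyltriphenylphosphonium bromide (17), C[P+](c1ccccc1)(c1ccccc1)c1ccccc1.[Br-]
Why: Wittig methylenation with the non-stabilized ylide converts the aldehyde into the vinyl group; aryl bromide and MOM ether are inert to the ylide.

Step 13
Reactants: 18 5-bromo-8-(methoxymethoxy)-2,2-dimethyl-6-vinylchroman; 2 prenyl bromide
Product: 21 8-(methoxymethoxy)-2,2-dimethyl-5-(3-methylbut-2-en-1-yl)-6-vinylchroman, via aryllithium 19 (not isolated), via arylcopper 20 (not isolated)
Conditions: n-BuLi, THF, −78 °C; CuBr·SMe2, −78 to −40 °C; 2, −78 to 0 °C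
Reagents that add atoms: prenyl bromide (2), CC(C)=CCBr
Why: Bromine–lithium exchange at −78 °C is faster than addition of n-BuLi to the styrene or ortho-lithiation beside the MOM ether, and transmetalation to copper followed by allylic substitution at the primary carbon of prenyl bromide should give the linear prenyl arene.

Step 14
Reactants: 8 2-(hydroxymethyl)-5-(methoxymethoxy)-4-(2-methylbut-3-en-2-yl)phenol; 21 8-(methoxymethoxy)-2,2-dimethyl-5-(3-methylbut-2-en-1-yl)-6-vinylchroman
Product: 23 racemic 7-(methoxymethoxy)-6-(2-methylbut-3-en-2-yl)-2-[8-(methoxymethoxy)-2,2-dimethyl-5-(3-methylbut-2-en-1-yl)chroman-6-yl]chroman, via ortho-quinone methide 22 (not isolated)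
Conditions: 8 (2 equiv, in portions), BHT (cat.), PhMe, 150 °C, sealed tube
Reagents that add atoms: none
Why: Heating should expel water from 8 in a 1,4-elimination, helped by the MOM-oxy group para to the benzylic carbon, to give ortho-quinone methide 22, an electron-poor 1-oxadiene that adds the electron-rich vinyl group of 21 in an inverse-electron-demand hetero-Diels–Alder reaction. The closest known reaction type is the thermal [4+2] addition of ortho-quinone methides from ortho-hydroxybenzyl alcohols to styrenes, which gives flavans. The one new ring, the flavan pyran, closes by intermolecular [4+2] cycloaddition that forms C3–C4 (Cβ–Cα) and O1–C2 (O–Cγ) in a single asynchronous event. The new stereocentre at C2 has no controlling element, so 23 is racemic, which is harmless because step 15 turns this carbon into a methylene. Chemoselectivity among the C=C bonds is needed and is secured because only the ring B vinyl group is conjugated with an arene and activated by the chroman oxygen para to it, whereas the prenyl and 1,1-dimethylallyl alkenes are isolated and hindered. Regiochemistry follows from polarization, the electrophilic methylidene carbon of 22 bonding to the terminal vinyl carbon and the oxygen to the benzylic carbon, which places ring B on the oxygen-bearing carbon; excess 8 and a radical inhibitor offset self-condensation of 22 and polymerization of the styrene.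

Step 15
Reactants: 23 racemic 7-(methoxymethoxy)-6-(2-methylbut-3-en-2-yl)-2-[8-(methoxymethoxy)-2,2-dimethyl-5-(3-methylbut-2-en-1-yl)chroman-6-yl]chroman
Product: 24 2-{3-[8-(methoxymethoxy)-2,2-dimethyl-5-(3-methylbut-2-en-1-yl)chroman-6-yl]propyl}-5-(methoxymethoxy)-4-(2-methylbut-3-en-2-yl)phenol
Conditions: Li, NH3 (l)/THF, −78 °C; NH4Cl
Reagents that add atoms: none
Why: Dissolving-metal cleavage of a benzyl aryl ether (Birch-type), in which electron transfer is followed by loss of the ring A phenoxide from C2, a second electron transfer and protonation of the benzylic anion by ammonia, removing the only stereocentre; without added alcohol the isolated alkenes, the MOM ethers and the arene rings should not be reduced.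

Step 16
Reactants: 24 2-{3-[8-(methoxymethoxy)-2,2-dimethyl-5-(3-methylbut-2-en-1-yl)chroman-6-yl]propyl}-5-(methoxymethoxy)-4-(2-methylbut-3-en-2-yl)phenol
Product: 25 kazinol D
Conditions: aq. HCl (3 M), MeOH, 40 °C
Reagents that add atoms: none
Why: Acid-catalysed acetal solvolysis removes both MOM groups; the ring B prenyl group has no ortho hydroxyl to cyclize onto, and the monosubstituted alkene of the 1,1-dimethylallyl group should not be protonated by dilute acid at this temperature.

**Compound list**
1 | 2,4-dihydroxybenzaldehyde | O=Cc1ccc(O)cc1O | starting material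
2 | prenyl bromide (1-bromo-3-methylbut-2-ene) | CC(C)=CCBr | starting material
3 | 2-hydroxy-4-[(3-methylbut-2-en-1-yl)oxy]benzaldehyde | O=Cc1ccc(OCC=C(C)C)cc1O | intermediate
4 | 4-[(3-methylbut-2-en-1-yl)oxy]-2-[(triisopropylsilyl)oxy]benzaldehyde | O=Cc1ccc(OCC=C(C)C)cc1O[Si](C(C)C)(C(C)C)C(C)C | intermediate
5 | 4-hydroxy-5-(2-methylbut-3-en-2-yl)-2-[(triisopropylsilyl)oxy]benzaldehyde | O=Cc1cc(C(C)(C)C=C)c(O)cc1O[Si](C(C)C)(C(C)C)C(C)C | intermediate
6 | 4-(methoxymethoxy)-5-(2-methylbut-3-en-2-yl)-2-[(triisopropylsilyl)oxy]benzaldehyde | O=Cc1cc(C(C)(C)C=C)c(OCOC)cc1O[Si](C(C)C)(C(C)C)C(C)C | intermediate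
7 | 2-hydroxy-4-(methoxymethoxy)-5-(2-methylbut-3-en-2-yl)benzaldehyde | O=Cc1cc(C(C)(C)C=C)c(OCOC)cc1O | intermediate
8 | 2-(hydroxymethyl)-5-(methoxymethoxy)-4-(2-methylbut-3-en-2-yl)phenol | OCc1cc(C(C)(C)C=C)c(OCOC)cc1O | intermediate
9 | 2-bromo-4,5-dimethoxybenzaldehyde | O=Cc1cc(OC)c(OC)cc1Br | starting material
10 | 2-bromo-4,5-dihydroxybenzaldehyde | O=Cc1cc(O)c(O)cc1Br | intermediate
11 | 3-chloro-3-methylbut-1-yne | C#CC(C)(C)Cl | starting material
12 | 2-bromo-5-hydroxy-4-[(2-methylbut-3-yn-2-yl)oxy]benzaldehyde | O=Cc1cc(O)c(OC(C)(C)C#C)cc1Br | intermediate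
13 | allenylphenol (not isolated): 2-bromo-4,5-dihydroxy-3-(3-methylbuta-1,2-dien-1-yl)benzaldehyde | O=Cc1cc(O)c(O)c(C=C=C(C)C)c1Br | intermediate
14 | 5-bromo-8-hydroxy-2,2-dimethyl-2H-chromene-6-carbaldehyde | O=Cc1cc(O)c2OC(C)(C)C=Cc2c1Br | intermediate
15 | 5-bromo-8-(methoxymethoxy)-2,2-dimethyl-2H-chromene-6-carbaldehyde | O=Cc1cc(OCOC)c2OC(C)(C)C=Cc2c1Br | intermediate
16 | 5-bromo-8-(methoxymethoxy)-2,2-dimethylchroman-6-carbaldehyde | O=Cc1cc(OCOC)c2OC(C)(C)CCc2c1Br | intermediate
17 | methyltriphenylphosphonium bromide | C[P+](c1ccccc1)(c1ccccc1)c1ccccc1.[Br-] | starting material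
18 | 5-bromo-8-(methoxymethoxy)-2,2-dimethyl-6-vinylchroman | C=Cc1cc(OCOC)c2OC(C)(C)CCc2c1Br | intermediate
19 | aryllithium (not isolated): [8-(methoxymethoxy)-2,2-dimethyl-6-vinylchroman-5-yl]lithium | [Li]c1c(C=C)cc(OCOC)c2OC(C)(C)CCc12 | intermediate
20 | arylcopper (not isolated): [8-(methoxymethoxy)-2,2-dimethyl-6-vinylchroman-5-yl]copper | [Cu]c1c(C=C)cc(OCOC)c2OC(C)(C)CCc12 | intermediate
21 | 8-(methoxymethoxy)-2,2-dimethyl-5-(3-methylbut-2-en-1-yl)-6-vinylchroman | C=Cc1cc(OCOC)c2OC(C)(C)CCc2c1CC=C(C)C | intermediate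
22 | ortho-quinone methide (not isolated): 3-(methoxymethoxy)-4-(2-methylbut-3-en-2-yl)-6-methylidenecyclohexa-2,4-dien-1-one | C=C1C=C(C(C)(C)C=C)C(OCOC)=CC1=O | intermediate
23 | racemic 7-(methoxymethoxy)-6-(2-methylbut-3-en-2-yl)-2-[8-(methoxymethoxy)-2,2-dimethyl-5-(3-methylbut-2-en-1-yl)chroman-6-yl]chroman | C=CC(C)(C)c1cc2CCC(Oc2cc1OCOC)c1cc(OCOC)c2OC(C)(C)CCc2c1CC=C(C)C | intermediate
24 | 2-{3-[8-(methoxymethoxy)-2,2-dimethyl-5-(3-methylbut-2-en-1-yl)chroman-6-yl]propyl}-5-(methoxymethoxy)-4-(2-methylbut-3-en-2-yl)phenol | C=CC(C)(C)c1cc(CCCc2cc(OCOC)c3OC(C)(C)CCc3c2CC=C(C)C)c(O)cc1OCOC | intermediate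
25 | kazinol D: 4-{3-[8-hydroxy-2,2-dimethyl-5-(3-methylbut-2-en-1-yl)chroman-6-yl]propyl}-6-(2-methylbut-3-en-2-yl)benzene-1,3-diol (no stereocentre) | C=CC(C)(C)c1cc(CCCc2cc(O)c3c(c2CC=C(C)C)CCC(C)(C)O3)c(O)cc1O | target

**Totals**
Total steps: 16. Longest linear sequence: 10 steps (steps 7–16, from 9); the ring A branch is 6 steps (1–6) before the union.

**Steps most likely to fail**

1. Step 14. At the temperature needed to dehydrate 8, the quinone methide may be used up by self-condensation with 8 or by dimerization faster than the ortho-substituted styrene captures it, and the styrene may polymerize. The fallback sets out from 8 and comes back at 23. The phenol of 8 is acylated selectively with Boc2O (i-Pr2NEt, cat. DMAP, CH2Cl2, 0 °C) to give tert-butyl [2-(hydroxymethyl)-5-(methoxymethoxy)-4-(2-methylbut-3-en-2-yl)phenyl] carbonate F1. Deprotonation of its benzylic alcohol with t-BuMgCl in THF at −78 °C in the presence of 21, then warming to 0 °C, moves the carbonate to the benzylic oxygen and expels tert-butyl carbonate. Magnesium-bound 22 is thus released slowly at low temperature, and its [4+2] addition to 21 gives 23.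

2. Step 15. Electron transfer may be diverted into Birch reduction of the electron-rich rings or into loss of MOM groups, giving phenoxides that resist further electron uptake, so that the benzylic C–O bond is cleaved incompletely; partial saturation of the terminal alkenes is also possible. The fallback sets out from 21 and 8 and comes back at 24; it builds the open chain by conjugate addition to the quinone methide, so no C–O bond has to be cleaved. Hydroboration of 21 with 9-BBN in THF, selective for the monosubstituted vinyl terminus over the trisubstituted prenyl alkene, gives 9-{2-[8-(methoxymethoxy)-2,2-dimethyl-5-(3-methylbut-2-en-1-yl)chroman-6-yl]ethyl}-9-borabicyclo[3.3.1]nonane F2. Oxidation with NaOH/H2O2 gives 2-[8-(methoxymethoxy)-2,2-dimethyl-5-(3-methylbut-2-en-1-yl)chroman-6-yl]ethan-1-ol F3. An Appel reaction (CBr4, PPh3, CH2Cl2) gives 6-(2-bromoethyl)-8-(methoxymethoxy)-2,2-dimethyl-5-(3-methylbut-2-en-1-yl)chroman F4, and magnesium in THF converts it into the Grignard reagent {2-[8-(methoxymethoxy)-2,2-dimethyl-5-(3-methylbut-2-en-1-yl)chroman-6-yl]ethyl}magnesium bromide F5. The carbonate F1, made from 8 as in the first fallback, is deprotonated with t-BuMgCl (1.0 equiv) at −78 °C, F5 is added and the mixture is warmed. 22 forms as before and F5 adds to its methylidene carbon in a 1,4-addition, which creates the Cα–Cβ bond and gives 24 after NH4Cl work-up.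

3. Step 3. The allyl group may be delivered partly to C3, the hot amine may pass the silyl group to the liberated phenol, and the ortho-(1,1-dimethylallyl)phenol formed may cyclize or undergo the abnormal Claisen rearrangement. The fallback sets out from 1 and comes back at 7, replacing steps 1–5; it installs the 1,1-dimethylallyl group by cross-coupling and not by a sigmatropic shift. Bromination of 1 (Br2, AcOH, rt), para to the 2-hydroxyl and ortho to the 4-hydroxyl, gives 5-bromo-2,4-dihydroxybenzaldehyde F6. MOMCl/i-Pr2NEt protects the non-chelated 4-hydroxyl to give 5-bromo-2-hydroxy-4-(methoxymethoxy)benzaldehyde F7. A γ-selective Suzuki–Miyaura coupling of F7 with prenylboronic acid pinacol ester, carried out with Pd(OAc)2, 1,1′-bis(di-tert-butylphosphino)ferrocene and K3PO4 in THF/H2O at 60 °C, joins the aryl carbon to the tertiary allyl terminus and gives 7.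

**Further compounds**
F1 | step 14 | tert-butyl [2-(hydroxymethyl)-5-(methoxymethoxy)-4-(2-methylbut-3-en-2-yl)phenyl] carbonate | C=CC(C)(C)c1cc(CO)c(OC(=O)OC(C)(C)C)cc1OCOC
F2 | step 15 | 9-{2-[8-(methoxymethoxy)-2,2-dimethyl-5-(3-methylbut-2-en-1-yl)chroman-6-yl]ethyl}-9-borabicyclo[3.3.1]nonane | C(Cc1cc(OCOC)c2OC(C)(C)CCc2c1CC=C(C)C)B1C2CCCC1CCC2
F3 | step 15 | 2-[8-(methoxymethoxy)-2,2-dimethyl-5-(3-methylbut-2-en-1-yl)chroman-6-yl]ethan-1-ol | OCCc1cc(OCOC)c2OC(C)(C)CCc2c1CC=C(C)C
F4 | step 15 | 6-(2-bromoethyl)-8-(methoxymethoxy)-2,2-dimethyl-5-(3-methylbut-2-en-1-yl)chroman | BrCCc1cc(OCOC)c2OC(C)(C)CCc2c1CC=C(C)C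
F5 | step 15 | {2-[8-(methoxymethoxy)-2,2-dimethyl-5-(3-methylbut-2-en-1-yl)chroman-6-yl]ethyl}magnesium bromide | Br[Mg]CCc1cc(OCOC)c2OC(C)(C)CCc2c1CC=C(C)C
F6 | step 3 | 5-bromo-2,4-dihydroxybenzaldehyde | O=Cc1cc(Br)c(O)cc1O
F7 | step 3 | 5-bromo-2-hydroxy-4-(methoxymethoxy)benzaldehyde | O=Cc1cc(Br)c(OCOC)cc1O
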